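The cyclopentenone is disconnected at C9–C10 and C8–C9, and the upper chain at C6–C7. The ring (C8–C12) holds its ketone C9 between the brominated alkene carbon C10 and the alkylidene carbon C8, and C6 sits cis to C9 on the exocyclic C7=C8 bond. This is the imprint of a syn acylmetalation of a C8≡C7 alkyne followed by coupling at C7. One palladium-catalysed operation therefore unites an iodoalkene–alkyne, carbon monoxide and an (E)-alkenylstannane, closing the ring and attaching the chain. The precursor is a (3R) tertiary propargylic acetate carrying a (Z)-2-bromo-2-iodovinyl group (iodine cis to C12) and the (Z)-octenyl chain; C12 comes from a Sharpless epoxidation.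

Key step: step 12

Remark: atoms carry prostanoid numbers (C1 ester carbonyl, C8–C12 ring, C13–C20 lower chain). The target SMILES is read as 5E,7Z,14Z with C12 R.
Assumption: pentylmagnesium bromide (ether solution), acetylene, the Ohira–Bestmann reagent and the catalysts named are purchased.
Remark: the halogen–metal exchange before the key step is run with magnesium, not lithium. The magnesium carbenoid survives at −78 °C and the acetylenic C–H is not deprotonated at that temperature.

Step 1
Reactants: 1 pentylmagnesium bromide; 2 acetylene; 3 methyl 2-(bromomethyl)acrylate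
Product: 6 methyl (4Z)-2-methylidenedec-4-enoate, via pentylcopper 4 (not isolated), via (Z)-hept-1-enylcopper 5 (not isolated)
Conditions: CuBr·SMe2 (1.0 equiv), Et2O/Me2S, −45 °C; HC≡CH (1.0 equiv), −25 °C; then 3, −78 → −20 °C
Reagents that add atoms: none
Why: Syn carbocupration of acetylene by the pentylcopper reagent gives the (Z)-alkenylcopper stereospecifically, and this attacks the 2-(bromomethyl)acrylate in an SN2′ addition–elimination (allylic substitution) that keeps the Z geometry.

Step 2
Reactants: 6 methyl (4Z)-2-methylidenedec-4-enoate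
Product: 7 (4Z)-2-methylidenedec-4-en-1-ol
Conditions: DIBAL-H (2.2 equiv), CH2Cl2, −78 → 0 °C; Rochelle salt work-up
Reagents that add atoms: none
Why: DIBAL-H reduction of an α,β-unsaturated ester proceeds by 1,2-hydride delivery to the allylic alcohol without conjugate reduction.

Step 3
Reactants: 7 (4Z)-2-methylidenedec-4-en-1-ol
Product: 8 [(2S)-2-[(2Z)-oct-2-en-1-yl]oxiran-2-yl]methanol
Conditions: Ti(OiPr)4 (10 mol%), L-(+)-diethyl tartrate (12 mol%), TBHP (2 equiv, anhydrous), 4 Å MS, CH2Cl2, −20 °C
Reagents that add atoms: tert-butyl hydroperoxide, CC(C)(C)OO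
Why: Sharpless asymmetric epoxidation under catalytic conditions: the titanium–L-(+)-tartrate complex binds the allylic hydroxyl and delivers oxygen to one face of the 1,1-disubstituted alkene, which sets the quaternary centre (C12, S in 8), while the remote Z-alkene has no directing hydroxyl and stays untouched.

Step 4
Reactants: 8 [(2S)-2-[(2Z)-oct-2-en-1-yl]oxiran-2-yl]methanol
Product: 9 (2R)-2-[(2Z)-oct-2-en-1-yl]oxirane-2-carbaldehyde
Conditions: TEMPO (10 mol%), PhI(OAc)2 (1.1 equiv), CH2Cl2, rt
Reagents that add atoms: none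
Why: TEMPO/PhI(OAc)2 (oxoammonium) oxidation stops at the aldehyde under neutral conditions, and the quaternary α-carbon cannot epimerise.

Step 5
Reactants: 9 (2R)-2-[(2Z)-oct-2-en-1-yl]oxirane-2-carbaldehyde
Product: 10 (2S)-2-ethynyl-2-[(2Z)-oct-2-en-1-yl]oxirane
Conditions: dimethyl (1-diazo-2-oxopropyl)phosphonate (1.3 equiv), K2CO3, MeOH, 0 °C → rt
Reagents that add atoms: dimethyl (1-diazo-2-oxopropyl)phosphonate, COP(=O)(OC)C(=[N+]=[N-])C(C)=O
Why: Seyferth–Gilbert homologation in the Ohira–Bestmann form converts the aldehyde into the terminal alkyne (C8≡C7) under carbonate conditions that leave the epoxide closed.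

Step 6
Reactants: 10 (2S)-2-ethynyl-2-[(2Z)-oct-2-en-1-yl]oxirane
Product: 11 (2S,4Z)-2-ethynyldec-4-ene-1,2-diol
Conditions: KOH (3 equiv), DMSO/H2O (1:1), 70 °C
Reagents that add atoms: water, O
Why: Base-mediated epoxide hydrolysis: hydroxide attacks the unsubstituted carbon (C11) in an SN2 opening, so the C12–O bond and its configuration are retained, and acid is avoided because it would ionise the tertiary propargylic carbon.

Step 7
Reactants: 11 (2S,4Z)-2-ethynyldec-4-ene-1,2-diol
Product: 12 (2S,4Z)-2-ethynyl-2-hydroxydec-4-enal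
Conditions: SO3·pyridine (3 equiv), DMSO, iPr2NEt, CH2Cl2, 0 °C; used without purification
Reagents that add atoms: none
Why: Parikh–Doering oxidation (activated DMSO) converts the primary alcohol into the aldehyde; the tertiary alcohol cannot be oxidised and this oxidant does not cleave the 1,2-diol.

Step 8
Reactants: 12 (2S,4Z)-2-ethynyl-2-hydroxydec-4-enal
Product: 13 (3R,5Z)-1,1-dibromo-3-ethynylundeca-1,5-dien-3-ol
Conditions: PPh3 (2 equiv), CBr4 (2 equiv), Zn dust (2 equiv), CH2Cl2, rt (ylide pre-formed); then 12, 0 °C → rt
Reagents that add atoms: carbon tetrabromide, BrC(Br)(Br)Br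
Why: Ramirez dibromo-olefination (first stage of the Corey–Fuchs sequence) is a Wittig reaction of Ph3P=CBr2, and pre-forming the ylide with zinc removes Ph3PBr2 so that the free tertiary propargylic alcohol is not activated.

Step 9
Reactants: 13 (3R,5Z)-1,1-dibromo-3-ethynylundeca-1,5-dien-3-ol
Product: 15 (1Z,3R,5Z)-1-bromo-3-ethynyl-1-iodoundeca-1,5-dien-3-ol, via magnesium carbenoid 14 (not isolated)
Conditions: i-PrMgCl·LiCl (2.2 equiv), THF, −78 °C, 20 min; then I2 (1.3 equiv) in THF, −78 → −40 °C; aq. Na2S2O3/NH4Cl; dark
Reagents that add atoms: iodine, II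
Why: Alkoxide-directed bromine–magnesium exchange of a 1,1-dibromoalkene: after O–H deprotonation the magnesium alkoxide steers exchange to the more hindered bromine cis to C12 (five-membered O–Mg chelate), and iodinolysis with retention places iodine cis to C12.

Step 10
Reactants: 15 (1Z,3R,5Z)-1-bromo-3-ethynyl-1-iodoundeca-1,5-dien-3-ol
Product: 16 (1Z,3R,5Z)-1-bromo-3-ethynyl-1-iodoundeca-1,5-dien-3-yl acetate
Conditions: Ac2O (5 equiv), DMAP (1 equiv), Et3N, CH2Cl2, rt, dark
Reagents that add atoms: acetic anhydride, CC(=O)OC(C)=O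
Why: DMAP-catalysed acylation (nucleophilic catalysis) of the tertiary alcohol installs the acetate of the target and also stops the hydroxyl from capturing the acylpalladium of step 12 as a butenolide.

Step 11
Reactants: 17 methyl hex-5-ynoate
Product: 18 methyl (5E)-6-(tributylstannyl)hex-5-enoate
Conditions: Bu3SnH (1.2 equiv), Pd2(dba)3 (0.5 mol%), Cy3P·HBF4 (2 mol%), iPr2NEt (4 mol%), CH2Cl2, 0 °C → rt
Reagents that add atoms: tributyltin hydride, CCCC[SnH](CCCC)CCCC
Why: Palladium-catalysed hydrostannation is a syn addition of Sn–H across the terminal alkyne, and the bulky tricyclohexylphosphine directs tin to the terminal carbon to give the (E)-alkenylstannane, the minor internal isomer being separable.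

Step 12
Reactants: 16 (1Z,3R,5Z)-1-bromo-3-ethynyl-1-iodoundeca-1,5-dien-3-yl acetate; 19 carbon monoxide; 18 methyl (5E)-6-(tributylstannyl)hex-5-enoate
Product: 22 methyl (5E,7Z)-7-[(2R)-2-acetoxy-4-bromo-2-[(2Z)-oct-2-en-1-yl]-5-oxocyclopent-3-en-1-ylidene]hept-5-enoate, via acylpalladium iodide 20 (not isolated), via alkenylpalladium iodide 21 (not isolated)
Conditions: Pd2(dba)3 (2.5 mol%), P(2-furyl)3 (10 mol%), CO (1 atm), THF, 45 °C; 18 (1.1 equiv) by syringe pump over 3 h; exclusion of light
Reagents that add atoms: none
Why: Pd(0) inserts into the C10–I bond, CO inserts to give acylpalladium 20, this adds syn across the tethered C8≡C7 alkyne to give the ketone-chelated alkenylpalladium 21, and 21 transmetalates with 18 and reductively eliminates, so C9–C10, C8–C9 and C6–C7 form in one catalytic cycle. The closest known reaction types are the cyclic acylpalladation of alkynes by acylpalladium species generated from iodoalkenes under CO and the Stille termination of carbopalladation cascades (carbonylative Stille coupling for the CO/tin pairing). The cyclopentenone closes in the 5-exo-dig mode, because a 6-endo syn addition would demand a trans double bond in the ring and a direct 4-exo carbopalladation without CO is too strained. No stereocentre is formed: C12 is a spectator and the 7Z geometry follows from the syn addition, C6 entering where palladium sat, cis to C9. The step needs insertion into C–I ahead of the geminal C–Br and the propargylic C–OAc, which the weaker C–I bond should secure, and ring closure ahead of Stille coupling, which the cis relation of iodine to C12, the fast intramolecular insertion and slow addition of 18 under 1 atm CO should secure. A phosphine-ligated Pd(0) source is chosen because electrophilic Pd(II) salts would trigger acyloxy migration of the 3-acyloxy-1,4-enyne, and 18 is kept near one equivalent so that the C10–Br bond of the product is not coupled.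

Compound list
1 | pentylmagnesium bromide | CCCCC[Mg]Br | starting material
2 | acetylene | C#C | starting material
3 | methyl 2-(bromomethyl)acrylate | C=C(CBr)C(=O)OC | starting material
4 | pentylcopper (MgBr2 complex, not isolated) | CCCCC[Cu] | intermediate
5 | (Z)-hept-1-enylcopper (MgBr2 complex, not isolated) | CCCCC/C=C\[Cu] | intermediate
6 | methyl (4Z)-2-methylidenedec-4-enoate | CCCCC/C=C\CC(=C)C(=O)OC | intermediate
7 | (4Z)-2-methylidenedec-4-en-1-ol | CCCCC/C=C\CC(=C)CO | intermediate
8 | [(2S)-2-[(2Z)-oct-2-en-1-yl]oxiran-2-yl]methanol | CCCCC/C=C\C[C@@]1(CO)OC1 | intermediate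
9 | (2R)-2-[(2Z)-oct-2-en-1-yl]oxirane-2-carbaldehyde | CCCCC/C=C\C[C@@]1(C=O)OC1 | intermediate
10 | (2S)-2-ethynyl-2-[(2Z)-oct-2-en-1-yl]oxirane | CCCCC/C=C\C[C@@]1(C#C)OC1 | intermediate
11 | (2S,4Z)-2-ethynyldec-4-ene-1,2-diol | CCCCC/C=C\C[C@@](C#C)(O)CO | intermediate
12 | (2S,4Z)-2-ethynyl-2-hydroxydec-4-enal | CCCCC/C=C\C[C@@](C#C)(O)C=O | intermediate
13 | (3R,5Z)-1,1-dibromo-3-ethynylundeca-1,5-dien-3-ol | CCCCC/C=C\C[C@@](C#C)(O)C=C(Br)Br | intermediate
14 | magnesium carbenoid: chloromagnesium alkoxide of 13 with the bromine cis to C12 replaced by MgCl (not isolated) | CCCCC/C=C\C[C@@](C#C)(O[Mg]Cl)/C=C(\[Mg]Cl)Br | intermediate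
15 | (1Z,3R,5Z)-1-bromo-3-ethynyl-1-iodoundeca-1,5-dien-3-ol | CCCCC/C=C\C[C@@](C#C)(O)/C=C(\I)Br | intermediate
16 | (1Z,3R,5Z)-1-bromo-3-ethynyl-1-iodoundeca-1,5-dien-3-yl acetate (cascade precursor) | CCCCC/C=C\C[C@@](C#C)(OC(C)=O)/C=C(\I)Br | intermediate
17 | methyl hex-5-ynoate | C#CCCCC(=O)OC | starting material
18 | methyl (5E)-6-(tributylstannyl)hex-5-enoate | CCCC[Sn](CCCC)(CCCC)/C=C/CCCC(=O)OC | intermediate
19 | carbon monoxide | [C-]#[O+] | starting material
20 | acylpalladium iodide from 16: C9 acyl on C10, cis to C12, ligands omitted (not isolated) | CCCCC/C=C\C[C@@](C#C)(OC(C)=O)/C=C(\C(=O)[Pd]I)Br | intermediate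
21 | alkenylpalladium iodide: cyclised, Pd on C7 cis to C9, ligands omitted (not isolated) | CCCCC/C=C\C[C@@]1(OC(C)=O)C=C(Br)C(=O)/C1=C\[Pd]I | intermediate
22 | methyl (5E,7Z)-7-[(2R)-2-acetoxy-4-bromo-2-[(2Z)-oct-2-en-1-yl]-5-oxocyclopent-3-en-1-ylidene]hept-5-enoate | CCCCC/C=C\C[C@@]1(OC(C)=O)C=C(Br)C(=O)/C1=C\C=C\CCCC(=O)OC | target

Total step count: 12
Longest linear sequence: 11 steps (steps 1–10, then step 12); step 11 is a one-step branch.

Steps most likely to fail

1. Step 12. What may go wrong: transmetalation of the stannane with the vinyl- or acylpalladium before ring closure (acyclic coupling), a second CO insertion at the chelated alkenylpalladium, coupling at the C10–Br bond of the product, or ionisation of the tertiary propargylic acetate by Pd(0). The fallback sets out from 13 and comes back at 22. It makes C6–C7 first and closes the ring by an intramolecular carbonylative Stille coupling, so that no three-component timing is needed.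
   - Iodinolysis of 18 (I2, CH2Cl2, 0 °C) should give methyl (5E)-6-iodohex-5-enoate F1.
   - Sonogashira coupling of F1 with the terminal alkyne of 13 (Pd(PPh3)2Cl2, CuI, Et3N, THF, rt; the vinyl iodide reacts ahead of the dibromoalkene) should give the dibromo enyne ester F2.
   - The directed exchange of step 9, now on a substrate without an acetylenic proton, should pass through the magnesium carbenoid F3 (not isolated) to the bromo-iodo enyne ester F4.
   - Hydroxyl-directed ruthenium-catalysed trans-hydrostannation ([Cp*RuCl]4, Bu3SnH, CH2Cl2, rt) should place tin on C8 and hydrogen on C7 anti to it, giving the C8-stannyl dienol F5 with tin cis to C6.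
   - Acetylation (Ac2O, DMAP, Et3N) should give the stannyl acetate F6.
   - Pd2(dba)3/AsPh3 under CO (1 atm, THF, 50 °C) should then insert into C10–I, take up CO and couple at C8 with retention, which places C9 cis to C6 and delivers 22.

2. Step 9. What may go wrong: exchange at the bromine trans to C12, α-elimination of the carbenoid to an alkyne, or protonation of the carbenoid by an acetylenic C–H, each of which erodes the geometry or the yield of the direct iodination. The fallback sets out from 13 and comes back at 15. It separates metalation from halogenation through a tin relay.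
   - Carbenoid 14 is generated as in step 9 and quenched with Bu3SnCl (−78 → −30 °C) to give the α-bromoalkenylstannane (1Z,3R,5Z)-1-bromo-3-ethynyl-1-(tributylstannyl)undeca-1,5-dien-3-ol F7.
   - F7 is a stable compound that can be freed from any geometric isomer by chromatography and assigned by NOE.
   - Iododestannylation (I2, CH2Cl2, 0 °C, dark) should proceed with retention to 15.

3. Step 8. What may go wrong: activation and ionisation of the free tertiary propargylic alcohol by phosphonium species, or self-condensation of the unprotected α-hydroxy aldehyde ahead of ylide addition. The fallback sets out from 11 and comes back at 13. It carries the tertiary oxygen as a silyl ether through the olefination.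
   - Bis-silylation (TESOTf, 2,6-lutidine, CH2Cl2, −78 → 0 °C) should give the bis(triethylsilyl) ether F8.
   - Swern conditions ((COCl)2, DMSO, CH2Cl2, −78 → −30 °C; Et3N) should oxidise the primary silyl ether directly, leaving the tertiary one, to the α-silyloxy aldehyde F9.
   - Ramirez olefination as in step 8 should give the silyl-protected dibromoalkene F10.
   - Buffered fluoride (TBAF, AcOH, THF, 0 °C) should release 13.

Further compounds
F1 | step 12 | methyl (5E)-6-iodohex-5-enoate | I/C=C/CCCC(=O)OC
F2 | step 12 | methyl (5E,9R,11Z)-9-(2,2-dibromoethenyl)-9-hydroxyheptadeca-5,11-dien-7-ynoate | CCCCC/C=C\C[C@@](C#C/C=C/CCCC(=O)OC)(O)C=C(Br)Br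
F3 | step 12 | magnesium carbenoid of F2: chloromagnesium alkoxide with the bromine cis to the carbinol carbon replaced by MgCl (not isolated) | CCCCC/C=C\C[C@@](C#C/C=C/CCCC(=O)OC)(O[Mg]Cl)/C=C(\[Mg]Cl)Br
F4 | step 12 | methyl (5E,9R,11Z)-9-[(Z)-2-bromo-2-iodoethenyl]-9-hydroxyheptadeca-5,11-dien-7-ynoate | CCCCC/C=C\C[C@@](C#C/C=C/CCCC(=O)OC)(O)/C=C(\I)Br
F5 | step 12 | methyl (5E,7Z,9R,11Z)-9-[(Z)-2-bromo-2-iodoethenyl]-9-hydroxy-8-(tributylstannyl)heptadeca-5,7,11-trienoate | CCCCC/C=C\C[C@@](/C(=C/C=C/CCCC(=O)OC)[Sn](CCCC)(CCCC)CCCC)(O)/C=C(\I)Br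
F6 | step 12 | methyl (5E,7Z,9R,11Z)-9-acetoxy-9-[(Z)-2-bromo-2-iodoethenyl]-8-(tributylstannyl)heptadeca-5,7,11-trienoate | CCCCC/C=C\C[C@@](/C(=C/C=C/CCCC(=O)OC)[Sn](CCCC)(CCCC)CCCC)(OC(C)=O)/C=C(\I)Br
F7 | step 9 | (1Z,3R,5Z)-1-bromo-3-ethynyl-1-(tributylstannyl)undeca-1,5-dien-3-ol | CCCCC/C=C\C[C@@](C#C)(O)/C=C(\[Sn](CCCC)(CCCC)CCCC)Br
F8 | step 8 | triethyl{[(2S,4Z)-2-ethynyl-2-[(triethylsilyl)oxy]dec-4-en-1-yl]oxy}silane | CCCCC/C=C\C[C@@](C#C)(O[Si](CC)(CC)CC)CO[Si](CC)(CC)CC
F9 | step 8 | (2S,4Z)-2-ethynyl-2-[(triethylsilyl)oxy]dec-4-enal | CCCCC/C=C\C[C@@](C#C)(O[Si](CC)(CC)CC)C=O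
F10 | step 8 | {[(3R,5Z)-1,1-dibromo-3-ethynylundeca-1,5-dien-3-yl]oxy}triethylsilane | CCCCC/C=C\C[C@@](C#C)(O[Si](CC)(CC)CC)C=C(Br)Br
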